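The plan opens the 18-membered ring at the ether bond between the oxygen on C2 of ring B (C1 ethylene bridge, C2 O, C3 OH) and the carbon of ring C that lies meta to its bridge. One palladium-catalysed C–O coupling closes the macrocycle from a linear four-ring chain that ends in a free phenol (ring B) and an aryl chloride (ring C). The step exploits the crowding of the ring B oxygen by C1 and C3, which speeds C–O reductive elimination, and the two ortho hydrogens at the ring C carbon. The chloride stays silent while two B-alkyl Suzuki couplings install both CH2CH2 bridges in saturated form.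

Key step: step 4

Remark: ring A is the para-phenylene ring. Ring B carries the bridge at C1, the ether oxygen at C2 and OH at C3. Ring C is the meta-phenylene ring. Ring D is the ring whose OH lies para to its bridge. The target has no stereocentre and no C=C bond, so its SMILES carries no stereo descriptor. Compounds 1, 2, 5 and 7 and 9-BBN-H are taken as catalogue chemicals.

Step 1
Reactants: 1 3-chlorostyrene; 2 5-bromo-2-methoxyphenol
Product: 4 5-[2-(3-chlorophenyl)ethyl]-2-methoxyphenol, via B-alkyl-9-BBN adduct 3 (not isolated)
Conditions: 1, 9-BBN-H (0.5 M in THF), 0 °C to rt; then 2, PdCl2(dppf) (5 mol %), 3 M aq NaOH, THF, 65 °C; aq NH4Cl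
Reagents that add atoms: 9-BBN-H (9-borabicyclo[3.3.1]nonane), B1C2CCCC1CCC2
Why: Anti-Markovnikov hydroboration of the styrene by 9-BBN-H followed by a B-alkyl Suzuki–Miyaura coupling should join the primary alkylborane to C5 of 2, because PdCl2(dppf) enters the C–Br bond but leaves the C–Cl bond of ring C untouched and the free phenol merely consumes one equivalent of base.

Step 2
Reactants: 4 5-[2-(3-chlorophenyl)ethyl]-2-methoxyphenol; 5 4-vinylphenylboronic acid
Product: 6 4-[2-(3-chlorophenyl)ethyl]-2-(4-ethenylphenoxy)-1-methoxybenzene
Conditions: Cu(OAc)2 (2 equiv), pyridine (5 equiv), 4 Å MS, CH2Cl2, rt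
Reagents that add atoms: none
Why: In this Chan–Lam–Evans O-arylation the aryl group passes from boron to copper and C–O reductive elimination from trivalent copper arylates the ring D phenol at room temperature, conditions that spare the vinyl group and the aryl chloride.

Step 3
Reactants: 6 4-[2-(3-chlorophenyl)ethyl]-2-(4-ethenylphenoxy)-1-methoxybenzene; 7 2-bromo-6-methoxyphenol
Product: 9 2-[2-(4-{5-[2-(3-chlorophenyl)ethyl]-2-methoxyphenoxy}phenyl)ethyl]-6-methoxyphenol, via B-alkyl-9-BBN adduct 8 (not isolated)
Conditions: 6, 9-BBN-H (0.5 M in THF), 0 °C to rt; then 7, PdCl2(dppf) (5 mol %), 3 M aq NaOH, THF, 65 °C; aq NH4Cl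
Reagents that add atoms: 9-BBN-H (9-borabicyclo[3.3.1]nonane), B1C2CCCC1CCC2
Why: The same hydroboration/B-alkyl Suzuki–Miyaura sequence should couple the primary alkylborane 8 with the C–Br bond of 7, the only bond in the mixture that PdCl2(dppf) can enter, and so delivers the A–B bridge saturated and the ring B phenol unprotected.

Step 4
Reactants: 9 2-[2-(4-{5-[2-(3-chlorophenyl)ethyl]-2-methoxyphenoxy}phenyl)ethyl]-6-methoxyphenol
Product: 10 marchantin C di-O-methyl ether (the 18-membered macrocycle with both phenolic oxygens as OMe)
Conditions: Pd(OAc)2 (10 mol %), tBuXPhos (20 mol %), K3PO4 (3 equiv), degassed toluene, 100 °C, 9 added by syringe pump (final 2 mM)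
Reagents that add atoms: none
Why: Zerovalent palladium carrying the bulky tBuXPhos ligand inserts into the C–Cl bond of ring C, the potassium phenoxide of ring B replaces chloride at divalent palladium, and C–O reductive elimination releases the diaryl ether and the catalyst. The closest known reaction type is the Buchwald–Hartwig diaryl ether synthesis, which accepts unactivated aryl chlorides and works best with ortho-substituted phenols. The single ring formed is the 18-membered macrocycle, closed end to end by contraction of a 19-membered aryl(aryloxo)palladacycle, so that after oxidative addition every bond-forming event is intramolecular. No stereocentre is created. Chemoselectivity is secured because 9 holds only one free OH and only one carbon–halogen bond, while slow addition into a dilute catalyst solution and the two flexible CH2CH2 bridges favour ring closure over oligomerisation. The C1 bridge and the C3 methoxy group that flank the phenoxide oxygen crowd the palladium centre and should speed the reductive elimination that normally limits the rate, and the ring C carbon with its two ortho hydrogens offers no steric resistance.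

Step 5
Reactants: 10 marchantin C di-O-methyl ether
Product: 11 marchantin C
Conditions: BBr3 (6 equiv), CH2Cl2, −78 °C to rt; then H2O
Reagents that add atoms: none
Why: BBr3 demethylation of aryl methyl ethers (Lewis acid complexation, then bromide attack at methyl) should free both phenols, since the diaryl ether C–O bonds and the CH2CH2 bridges are inert to the reagent.

Compound list
1 | 3-chlorostyrene (1-chloro-3-ethenylbenzene) | C=Cc1cccc(Cl)c1 | starting material
2 | 5-bromo-2-methoxyphenol | COc1ccc(Br)cc1O | starting material
3 | 9-[2-(3-chlorophenyl)ethyl]-9-borabicyclo[3.3.1]nonane (not isolated) | Clc1cccc(CCB2C3CCCC2CCC3)c1 | intermediate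
4 | 5-[2-(3-chlorophenyl)ethyl]-2-methoxyphenol | COc1ccc(CCc2cccc(Cl)c2)cc1O | intermediate
5 | 4-vinylphenylboronic acid | C=Cc1ccc(B(O)O)cc1 | starting material
6 | 4-[2-(3-chlorophenyl)ethyl]-2-(4-ethenylphenoxy)-1-methoxybenzene | COc1ccc(CCc2cccc(Cl)c2)cc1Oc1ccc(C=C)cc1 | intermediate
7 | 2-bromo-6-methoxyphenol | COc1cccc(Br)c1O | starting material
8 | 9-[2-(4-{5-[2-(3-chlorophenyl)ethyl]-2-methoxyphenoxy}phenyl)ethyl]-9-borabicyclo[3.3.1]nonane (not isolated) | COc1ccc(CCc2cccc(Cl)c2)cc1Oc1ccc(CCB2C3CCCC2CCC3)cc1 | intermediate
9 | 2-[2-(4-{5-[2-(3-chlorophenyl)ethyl]-2-methoxyphenoxy}phenyl)ethyl]-6-methoxyphenol | COc1ccc(CCc2cccc(Cl)c2)cc1Oc1ccc(CCc2cccc(OC)c2O)cc1 | intermediate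
10 | marchantin C di-O-methyl ether | COc1ccc2cc1Oc1ccc(cc1)CCc1cccc(OC)c1Oc1cccc(c1)CC2 | intermediate
11 | marchantin C | Oc1ccc2cc1Oc1ccc(cc1)CCc1cccc(O)c1Oc1cccc(c1)CC2 | target

Total step count: 5. Longest linear sequence: 5 steps (1 to 5).

Steps most likely to fail

1. Step 4 (key step). Intermolecular coupling may outrun ring closure. The aryl(aryloxo)palladium species may also stall before reductive elimination and drift into reductive loss of chlorine. The fallback sets out from 9, comes back at 10, and inverts the polarity of ring C. Palladium-catalysed borylation of the C–Cl bond of 9 with B2(OH)4 (Pd(OAc)2, XPhos, KOAc, EtOH, 80 °C) should give [3-(2-{3-[4-(2-(2-hydroxy-3-methoxyphenyl)ethyl)phenoxy]-4-methoxyphenyl}ethyl)phenyl]boronic acid F1. An oxidative Chan–Lam–Evans macrocyclisation of this acid (Cu(OAc)2, pyridine, 4 Å MS, CH2Cl2, 1 mM, dry air, rt) then closes the same O–C bond at room temperature to 10.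

2. Step 3. Oxidative addition into the electron-rich ortho-bromophenoxide may be so slow that the alkylborane is lost through protodeboronation or β-hydride elimination. The fallback sets out from 6 (with 7), comes back at 9, and needs no fragile organoborane, so forcing conditions can be used. Mizoroki–Heck arylation of the vinyl group of 6 with 7 (Pd(OAc)2, P(o-tol)3, NaOAc, DMA, 120 °C), in which the phenol stays largely un-ionised, should give 2-[(E)-2-(4-{5-[2-(3-chlorophenyl)ethyl]-2-methoxyphenoxy}phenyl)ethenyl]-6-methoxyphenol F2. Hydrogenation over Pd/C poisoned with Ph2S (H2 1 atm, EtOAc, rt) should then saturate the alkene without touching the C–Cl bond and give 9.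

3. Step 2. Protodeboronation, homocoupling or copper-induced polymerisation of the vinyl boronic acid may consume 5 before the ortho-methoxy phenol is arylated. The fallback sets out from 4, comes back at 6, and builds the A–D ether by addition–elimination instead of oxidative coupling. Nucleophilic aromatic substitution of 4-fluorobenzaldehyde by the phenoxide of 4 (K2CO3, DMF, 120 °C) should give 4-{5-[2-(3-chlorophenyl)ethyl]-2-methoxyphenoxy}benzaldehyde F3. Wittig methylenation (MePPh3Br, KOtBu, THF, 0 °C) then converts the aldehyde into the styrene 6.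

Further compounds
F1 | step 4 | [3-(2-{3-[4-(2-(2-hydroxy-3-methoxyphenyl)ethyl)phenoxy]-4-methoxyphenyl}ethyl)phenyl]boronic acid | COc1ccc(CCc2cccc(B(O)O)c2)cc1Oc1ccc(CCc2cccc(OC)c2O)cc1
F2 | step 3 | 2-[(E)-2-(4-{5-[2-(3-chlorophenyl)ethyl]-2-methoxyphenoxy}phenyl)ethenyl]-6-methoxyphenol | COc1ccc(CCc2cccc(Cl)c2)cc1Oc1ccc(/C=C/c2cccc(OC)c2O)cc1
F3 | step 2 | 4-{5-[2-(3-chlorophenyl)ethyl]-2-methoxyphenoxy}benzaldehyde | COc1ccc(CCc2cccc(Cl)c2)cc1Oc1ccc(C=O)cc1
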